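**Retrosynthetic overview**
- The target is released last by fluoride cleavage of a triisopropylsilyl ether on the guaiacyl ring (ring B).
- Key disconnection: the C4–OMe bond. The protected dienone comes from a 2-allyl-5-methoxy-4-alkylphenol and methanol by a catalyst-controlled oxidative dearomatisation that creates the quaternary (4S) centre.
- The allyl group comes from an aromatic Claisen rearrangement of the ring A allyl ether.
- The CH2–ring B bond comes from a B-alkyl Suzuki coupling of an (R)-2-arylpropyl boronate with silyl-protected 4-bromo-2-methoxyphenol. The C8 centre comes from cobalt-catalysed asymmetric hydroboration of the α-methylstyrene made from 4-bromo-3-methoxyphenol and isopropenyl boronate.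
- Rings: none is constructed. Both six-membered rings are bought as bromophenols (ring B is protected first, ring A is elaborated), and ring A is converted from arene to cyclohexadienone in the penultimate step.

Assumption: the absolute sense of induction of the cobalt ligand (step 3) is taken from the working model; if a first run shows the opposite sense, the mirror-image ligand (equally accessible) is used and nothing else changes. The enantiomer of the new iodoarene catalyst (step 7; both equally accessible) is chosen after a first run.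

Iodoarene catalyst of step 7 (not a numbered compound; prepared from 2-iodoresorcinol, ethyl lactate and 2,6-diphenylaniline; the structure does not show its hand): C2-symmetric 2,2'-[(2-iodo-1,3-phenylene)bis(oxy)]bis[N-(2,6-diphenylphenyl)propanamide], SMILES CC(Oc1cccc(OC(C)C(=O)Nc2c(-c3ccccc3)cccc2-c2ccccc2)c1I)C(=O)Nc1c(-c2ccccc2)cccc1-c1ccccc1

**Step 1**
Reactants: 1 4-bromo-2-methoxyphenol
Product: 2 (4-bromo-2-methoxyphenoxy)triisopropylsilane
Conditions: TIPSCl (1.2 equiv), imidazole (2.5 equiv), DMF, 23 to 40 °C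
Reagents that add atoms: chlorotriisopropylsilane (TIPSCl), CC(C)[Si](Cl)(C(C)C)C(C)C
Why: Standard silylation of a phenol (silyl chloride/imidazole); the bulky silyl ether masks ring B against the oxidant of step 7 and withstands aqueous base and heat; no stereocentre is involved.

**Step 2**
Reactants: 3 4-bromo-3-methoxyphenol; 4 4,4,5,5-tetramethyl-2-(prop-1-en-2-yl)-1,3,2-dioxaborolane
Product: 5 3-methoxy-4-(prop-1-en-2-yl)phenol
Conditions: Pd(OAc)2 (2 mol%), SPhos (4 mol%), K3PO4 (3 equiv), 1,4-dioxane/H2O (5:1), 80 °C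
Reagents that add atoms: none
Why: Suzuki–Miyaura coupling; SPhos-ligated zerovalent palladium inserts into electron-rich, ortho-substituted aryl bromides and tolerates the free phenol; no stereocentre is formed.

**Step 3**
Reactants: 5 3-methoxy-4-(prop-1-en-2-yl)phenol
Product: 8 3-methoxy-4-[(2R)-1-(4,4,5,5-tetramethyl-1,3,2-dioxaborolan-2-yl)propan-2-yl]phenol, via aryl borate alkene 6 (not isolated), via bis-boryl adduct 7 (not isolated)
Conditions: HBpin (2.3 equiv), CoCl2 (2 mol%), 2-[(4R)-4-tert-butyl-4,5-dihydro-1,3-oxazol-2-yl]-6-{1-[(2,6-diisopropylphenyl)imino]ethyl}pyridine (2.2 mol%), NaBHEt3 (6 mol%), THF, 23 °C; then aq NH4Cl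
Reagents that add atoms: pinacolborane (HBpin), [H]B1OC(C)(C)C(C)(C)O1
Why: Cobalt-hydride-catalysed anti-Markovnikov asymmetric hydroboration of a 1,1-disubstituted aryl alkene; the phenol is first capped as its aryl borate (H2 is lost), the cobalt hydride then adds to one alkene face selected by the oxazoline and sets C8 as R, and the oxygen–boron bond is hydrolysed on work-up.

**Step 4**
Reactants: 8 3-methoxy-4-[(2R)-1-(4,4,5,5-tetramethyl-1,3,2-dioxaborolan-2-yl)propan-2-yl]phenol; 2 (4-bromo-2-methoxyphenoxy)triisopropylsilane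
Product: 9 3-methoxy-4-[(2R)-1-{3-methoxy-4-[(triisopropylsilyl)oxy]phenyl}propan-2-yl]phenol
Conditions: Pd(OAc)2 (5 mol%), RuPhos (10 mol%), K3PO4 (4 equiv), toluene/H2O (10:1), 90 °C
Reagents that add atoms: none
Why: B-alkyl Suzuki–Miyaura coupling of a primary alkyl pinacol boronate; the bulky electron-rich phosphine makes reductive elimination faster than β-hydride elimination, and the C8 centre (β to boron) is not touched.

**Step 5**
Reactants: 9 3-methoxy-4-[(2R)-1-{3-methoxy-4-[(triisopropylsilyl)oxy]phenyl}propan-2-yl]phenol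
Product: 10 triisopropyl{2-methoxy-4-[(2R)-2-[2-methoxy-4-(prop-2-en-1-yloxy)phenyl]propyl]phenoxy}silane
Conditions: allyl bromide (1.5 equiv), K2CO3 (2 equiv), acetone, 56 °C
Reagents that add atoms: allyl bromide, C=CCBr
Why: Williamson ether synthesis on the only free phenol (ring A); the hindered aryl silyl ether of ring B is stable to carbonate in acetone.

**Step 6**
Reactants: 10 triisopropyl{2-methoxy-4-[(2R)-2-[2-methoxy-4-(prop-2-en-1-yloxy)phenyl]propyl]phenoxy}silane
Product: 12 5-methoxy-4-[(2R)-1-{3-methoxy-4-[(triisopropylsilyl)oxy]phenyl}propan-2-yl]-2-(prop-2-en-1-yl)phenol, via ortho-dienone 11 (not isolated)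
Conditions: PhNEt2, 190 °C, sealed tube
Reagents that add atoms: none
Why: Aromatic Claisen rearrangement ([3,3]-sigmatropic shift, then tautomerisation); the allyl group goes to the open ortho carbon para to the methoxy group (C2) and not to the carbon squeezed between the two oxygens (C6), as allyl 3,4-dialkoxyphenyl ethers do; the amine solvent suppresses acid-catalysed cyclisation and C8 is not affected.

**Step 7**
Reactants: 12 5-methoxy-4-[(2R)-1-{3-methoxy-4-[(triisopropylsilyl)oxy]phenyl}propan-2-yl]-2-(prop-2-en-1-yl)phenol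
Product: 13 (4S)-4,5-dimethoxy-4-[(2R)-1-{3-methoxy-4-[(triisopropylsilyl)oxy]phenyl}propan-2-yl]-2-(prop-2-en-1-yl)cyclohexa-2,5-dien-1-one
Conditions: C2-symmetric 2,2'-[(2-iodo-1,3-phenylene)bis(oxy)]bis[N-(2,6-diphenylphenyl)propanamide] (10 mol%, enantiomer selected for the (4S)-dienone), mCPBA (1.2 equiv, slow addition), MeOH/CH2Cl2 (1:1), −30 °C
Reagents that add atoms: methanol, CO
Why: Proposed new method: catalyst-controlled para-methoxylative dearomatisation of a phenol; mCPBA oxidises the iodoarene to an aryl trivalent-iodine dimethoxide, phenol 12 exchanges onto iodine, and in this weakly ionising medium (no fluorinated alcohol) methanol attacks C4 (activated by the ortho methoxy group and leading to a vinylogous ester) in an SN2′-type step while the phenoxide is still bound to iodine, so that the chosen enantiomer's folded lactamide arms (N–H to iodine-bound oxygen hydrogen bonds, a terphenyl wall stacked over one ring face, one rotamer about the iodine–oxygen bond enforced by the ortho-allyl group) leave open only the face that gives 4S and override the weak 1,2-induction from C8, with monovalent iodoarene released for re-oxidation; the closest known reaction types are chiral aryl-iodide-catalysed oxidative dearomatisations of phenols (ortho-spirolactonisation, para-hydroxylation, para-fluorination) and the achiral PhI(OAc)2/MeOH synthesis of p-quinol methyl ethers.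

**Step 8**
Reactants: 13 (4S)-4,5-dimethoxy-4-[(2R)-1-{3-methoxy-4-[(triisopropylsilyl)oxy]phenyl}propan-2-yl]-2-(prop-2-en-1-yl)cyclohexa-2,5-dien-1-one
Product: 14 (4S)-4-[(2R)-1-(4-hydroxy-3-methoxyphenyl)propan-2-yl]-4,5-dimethoxy-2-(prop-2-en-1-yl)cyclohexa-2,5-dien-1-one
Conditions: TBAF (1.2 equiv), AcOH (1.2 equiv), THF, 0 °C
Reagents that add atoms: none
Why: Fluoride cleavage of an aryl silyl ether; acetic acid buffers the phenoxide so that the dienone, the tertiary allylic methyl ether and both stereocentres are left alone.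

**Compound list**
1 | 4-bromo-2-methoxyphenol | COc1cc(Br)ccc1O | starting material
2 | (4-bromo-2-methoxyphenoxy)triisopropylsilane | COc1cc(Br)ccc1O[Si](C(C)C)(C(C)C)C(C)C | intermediate
3 | 4-bromo-3-methoxyphenol | COc1cc(O)ccc1Br | starting material
4 | 4,4,5,5-tetramethyl-2-(prop-1-en-2-yl)-1,3,2-dioxaborolane | CC(=C)B1OC(C)(C)C(C)(C)O1 | starting material
5 | 3-methoxy-4-(prop-1-en-2-yl)phenol | COc1cc(O)ccc1C(C)=C | intermediate
6 | 2-[3-methoxy-4-(prop-1-en-2-yl)phenoxy]-4,4,5,5-tetramethyl-1,3,2-dioxaborolane (not isolated) | COc1cc(OB2OC(C)(C)C(C)(C)O2)ccc1C(C)=C | intermediate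
7 | 2-{3-methoxy-4-[(2R)-1-(4,4,5,5-tetramethyl-1,3,2-dioxaborolan-2-yl)propan-2-yl]phenoxy}-4,4,5,5-tetramethyl-1,3,2-dioxaborolane (not isolated) | COc1cc(OB2OC(C)(C)C(C)(C)O2)ccc1[C@H](C)CB1OC(C)(C)C(C)(C)O1 | intermediate
8 | 3-methoxy-4-[(2R)-1-(4,4,5,5-tetramethyl-1,3,2-dioxaborolan-2-yl)propan-2-yl]phenol | COc1cc(O)ccc1[C@H](C)CB1OC(C)(C)C(C)(C)O1 | intermediate
9 | 3-methoxy-4-[(2R)-1-{3-methoxy-4-[(triisopropylsilyl)oxy]phenyl}propan-2-yl]phenol | COc1cc(O)ccc1[C@H](C)Cc1ccc(O[Si](C(C)C)(C(C)C)C(C)C)c(OC)c1 | intermediate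
10 | triisopropyl{2-methoxy-4-[(2R)-2-[2-methoxy-4-(prop-2-en-1-yloxy)phenyl]propyl]phenoxy}silane | C=CCOc1ccc([C@H](C)Cc2ccc(O[Si](C(C)C)(C(C)C)C(C)C)c(OC)c2)c(OC)c1 | intermediate
11 | 3-methoxy-4-[(2R)-1-{3-methoxy-4-[(triisopropylsilyl)oxy]phenyl}propan-2-yl]-6-(prop-2-en-1-yl)cyclohexa-2,4-dien-1-one (C6 epimers, not isolated) | C=CCC1C=C([C@H](C)Cc2ccc(O[Si](C(C)C)(C(C)C)C(C)C)c(OC)c2)C(OC)=CC1=O | intermediate
12 | 5-methoxy-4-[(2R)-1-{3-methoxy-4-[(triisopropylsilyl)oxy]phenyl}propan-2-yl]-2-(prop-2-en-1-yl)phenol | C=CCc1cc([C@H](C)Cc2ccc(O[Si](C(C)C)(C(C)C)C(C)C)c(OC)c2)c(OC)cc1O | intermediate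
13 | (4S)-4,5-dimethoxy-4-[(2R)-1-{3-methoxy-4-[(triisopropylsilyl)oxy]phenyl}propan-2-yl]-2-(prop-2-en-1-yl)cyclohexa-2,5-dien-1-one | C=CCC1=C[C@@](OC)([C@H](C)Cc2ccc(O[Si](C(C)C)(C(C)C)C(C)C)c(OC)c2)C(OC)=CC1=O | intermediate
14 | (4S)-4-[(2R)-1-(4-hydroxy-3-methoxyphenyl)propan-2-yl]-4,5-dimethoxy-2-(prop-2-en-1-yl)cyclohexa-2,5-dien-1-one | C=CCC1=C[C@@](OC)([C@H](C)Cc2ccc(O)c(OC)c2)C(OC)=CC1=O | target

**Step count**
Total: 8 steps (preparation of the iodoarene catalyst not counted). Longest linear sequence: 7 steps (3 to 14, steps 2 to 8); step 1 is a one-step side branch.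

**Steps most likely to fail, with fallbacks**

Step 7 (the new dearomatisation). Facial control at the para carbon, far from iodine, may be poor. Methanol may also attack C2 or C6, ring B may attack C4 to give a spiro-indane, and the peracid may epoxidise the allyl group. Fallback with known chemistry: setting out from 12, PhI(OAc)2 in MeOH at 0 °C gives the p-quinol methyl ether without catalyst control, as a mixture of 13 and its C4 epimer (4R)-4,5-dimethoxy-4-[(2R)-1-{3-methoxy-4-[(triisopropylsilyl)oxy]phenyl}propan-2-yl]-2-(prop-2-en-1-yl)cyclohexa-2,5-dien-1-one F3. The two diastereomers are separated on silica or by preparative HPLC. F3 is returned to 12 with zinc in acetic acid (reductive rearomatisation with loss of methanol) and recycled. The route is rejoined at 13.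

Step 3 (asymmetric hydroboration). The ortho methoxy group twists the alkene out of the arene plane and may lower rate and ee, and the phenol has to be capped in the flask. Fallback: replace the hydroboration and the B-alkyl coupling by hydrogenation. Setting out from 5, a Heck reaction with aryl bromide 2 (Pd2(dba)3, P(tBu)3, Cy2NMe, dioxane, 80 °C) gives 3-methoxy-4-[(1E)-1-{3-methoxy-4-[(triisopropylsilyl)oxy]phenyl}prop-1-en-2-yl]phenol F1. F1 is hydrogenated with [Ir(cod)(L)]BArF, L = (S)-4-tert-butyl-2-[2-(diphenylphosphanyl)phenyl]-4,5-dihydro-1,3-oxazole (ligand enantiomer chosen for R), under H2 (50 bar) in CH2Cl2. This sets C8 and comes back to the route at 9, so step 4 is skipped as well.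

Step 6 (Claisen rearrangement). Some migration to C6, or thermal damage at 190 °C, would cost material at a late stage. Fallback: install the allyl group by cross-coupling. Setting out from 9, NBS (1.0 equiv, MeCN, −20 °C) brominates ring A ortho to the hydroxyl and para to the methoxy group to give 2-bromo-5-methoxy-4-[(2R)-1-{3-methoxy-4-[(triisopropylsilyl)oxy]phenyl}propan-2-yl]phenol F2. Stille coupling of F2 with allyltributylstannane (Pd(PPh3)4, toluene, 100 °C) comes back to the route at 12, and steps 5 and 6 are skipped.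

**Further compounds**
F1 | step 3 | 3-methoxy-4-[(1E)-1-{3-methoxy-4-[(triisopropylsilyl)oxy]phenyl}prop-1-en-2-yl]phenol | COc1cc(O)ccc1/C(C)=C/c1ccc(O[Si](C(C)C)(C(C)C)C(C)C)c(OC)c1
F2 | step 6 | 2-bromo-5-methoxy-4-[(2R)-1-{3-methoxy-4-[(triisopropylsilyl)oxy]phenyl}propan-2-yl]phenol | Brc1cc([C@H](C)Cc2ccc(O[Si](C(C)C)(C(C)C)C(C)C)c(OC)c2)c(OC)cc1O
F3 | step 7 | (4R)-4,5-dimethoxy-4-[(2R)-1-{3-methoxy-4-[(triisopropylsilyl)oxy]phenyl}propan-2-yl]-2-(prop-2-en-1-yl)cyclohexa-2,5-dien-1-one | C=CCC1=C[C@](OC)([C@H](C)Cc2ccc(O[Si](C(C)C)(C(C)C)C(C)C)c(OC)c2)C(OC)=CC1=O
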